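## Analysis of the target

The target 25 is a cis-fused decalin of the eudesmane type, with ring A = C1, C2, C3, C4, C5, C10 and ring B = C5 to C10; the same locants are used for the hydrindane intermediates, whose five-membered ring is C1, C2, C3, C5, C10. Ring A carries at C3 the ester of (2S,3S)-2,3-epoxy-2-methylbutanoic (epoxyangelic) acid and at C4 a tertiary acetate beside a methyl group, while ring B carries the C8 ketone, the C7 isopropyl group and the angular C10 methyl group. The core has five stereocentres, C3 (R), C4 (S), C5 (S), C7 (R) and C10 (R), and the acyl group has two more; H-5, both methyl groups and the isopropyl group lie on the β face and both ring A oxygens on the α face, so the ring fusion and the 3,4-diol are both cis. In the chair–chair conformer that avoids a syn-diaxial contact of the C4 and C10 methyl groups, the C3 ester and the isopropyl group are equatorial and the C4 acetate is axial, and C7, which is epimerisable next to the ketone, has its thermodynamic configuration. The sensitive groups are the epoxide of the α,β-epoxy ester, two esters on vicinal cis oxygens (acyl migration, elimination of the tertiary acetate) and the enolisable ketone. The hard part is the contiguous array C3–C4–C5–C10 with two fully substituted carbons, the absolute configuration of the quaternary C10, and the acetylation of an axial tertiary alcohol next to a hindered ester. The strategy rests on C4: a tertiary, methyl-bearing carbinol next to the C3 oxygen is a 2-hydroxy-2-methylcyclohexanone in disguise. That is the product of an α-ketol rearrangement of a 1-acetylcyclopentanol in which C5 has moved from C3 to the acetyl carbon, so ring A can be grown out of the five-membered ring of a cis-hydrindane.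

## Retrosynthetic reasoning

**C4 acetate and C3 ester, from 25 back to 22 and 4.** The acetyl C–O bond at C4 is cut first, giving tertiary alcohol 24, because the axial tertiary hydroxyl is the least reactive oxygen and should be acylated last under forcing conditions. The acyl C–O bond at C3 is cut next, giving diol ketone 22 and epoxy acid 4. The secondary equatorial hydroxyl of 22 is the only one that reacts under mild esterification. Joining the enantiopure acid late keeps the epoxide out of all the earlier chemistry.

**C8 ketone, C7 and the C3 carbinol, from 22 back to 20.** The C8 ketone of 22 is traced back to the silyl enol ether in diol 21. The enol ether hides the ketone from the organolithium, the Lewis acid and the hydride used earlier. It also postpones the creation of the C7 stereocentre to the decalin stage, where equilibration clearly favours the equatorial 7β-isopropyl group. The C3 carbinol of 21 comes from ketone 20 by hydride addition to the β face, away from the axial 4α-hydroxyl.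

**Ring A, from 20 back to 19, the key disconnection.** The C4–C5 bond of α-ketol 20 is cut and C5 is reconnected to C3, which gives the acetyl carbinol 19 on a cis-hydrindane. No other cut in ring A turns the C4 carbinol, its methyl group and the C3 carbonyl into a single functional group of the precursor. The forward step must move C5 and not C2, and must place the new C4 oxygen on the α face.

**Acetyl carbinol, from 19 back to 15 and 16.** The bond between C3 and the acetyl carbon is cut. Acyloin 19 comes from enol ether 18, the adduct of ketone 15 and the lithiated form 17 of vinyl ether 16. The addition has to occur on the convex β face, so that the hydroxyl ends up α.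

**Absolute configuration and ring B, from 15 back to 9 and 10.** Ketone 15 is obtained from racemic ketone 11 by resolution through the diastereomeric adduct 14 with sulfoximine 12. An enantioselective cycloaddition is not relied on, because a β-alkyl cycloalkenone lies outside the demonstrated scope of chiral Lewis acid catalysts. In 11 the bonds C5–C6 and C9–C10 are cut, which leads to diene 9 and enone 10. This cycloaddition delivers all carbons of ring B, the quaternary C10, the cis fusion and the masked C8 ketone in one operation. The silyloxy group of 9 directs its neighbouring terminus (C9) to the β-carbon of 10 (C10).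

**Diene, from 9 back to 5.** Diene 9 is the silyl enol ether of enone 8. Its only enolisable position is the methyl group, so the diene forms with one regiochemistry. Enone 8 comes from aldehyde 5 by α-methylenation to enal 6, addition of a methyl nucleophile to give alcohol 7, and oxidation.

**Epoxy acid, from 4 back to 1.** Acid 4 is the oxidation product of epoxy alcohol 3. Alcohol 3 is made by asymmetric epoxidation of allylic alcohol 2, the reduction product of acid 1. The Z geometry of 1 becomes the cis relationship of the carboxyl group and the C3 methyl group in 4.

## Alternatives that were turned down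

Alternative 1: Ring B is traced back to a cyclobutane. Irradiation of 3-methylcyclohex-2-en-1-one A1 in the presence of allene A2 should give the head-to-head [2+2] adduct A3, in which C9–C10 is in place and a temporary C5–C8 bond holds a methylenecyclobutane. Ozonolysis of the methylene group at C8 and strain-driven opening of the four-membered ring would follow.
- For: the photocycloaddition forms the quaternary C10 and the cis ring junction reliably from two very simple compounds. It does not depend on a hindered Lewis-acid cycloaddition, and on this point it is more robust than step 8 of the chosen route.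
- Against: A3 holds only part of the skeleton. C6, C7 and the isopropyl group must still be added and ring B closed again. The C4 ketone then needs a methyl addition, and the C3 oxygen must be introduced on the concave face, cis to the C4 oxygen.
- Against: the photoreaction is racemic, so a resolution is needed here as well.
- Comparison: the chosen strategy brings in all ring B carbons in one cycloaddition and creates the C4 carbinol and ring A together, so its sequence after the key step is shorter.

Alternative 2: Ring B is again made by cutting C5–C6 and C9–C10, but with a quinone as ring A. The quinone 2-methoxy-5-methyl-1,4-benzoquinone A4 would react through its methyl-substituted double bond with 2-(tert-butyldimethylsilyloxy)-3-isopropylbuta-1,3-diene A5, catalysed by the chiral Lewis acid prepared from TiCl2(OiPr)2 and enantiopure BINOL, to give the cis-fused adduct A6.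
- For: quinones are excellent dienophiles, and catalytic enantioselective quinone cycloadditions are established. On reactivity and on absolute control this alternative is stronger than the chosen route, which uses a sluggish enone and a resolution. The methoxy group deactivates its own double bond and already marks C3 as oxygenated.
- Against: A6 has one carbonyl too many (C1), which must be deleted selectively in the presence of the C4 carbonyl. C4 still needs a stereocontrolled methyl addition, and C3 must be reduced to the α-carbinol from an enol ether. These are many redox and chemoselectivity steps after the key step.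
- Comparison: the chosen ring expansion gives exactly the oxidation pattern of ring A with no surplus oxygen, and both ring A stereocentres follow from convex-face additions.

Alternative 3: The C10–methyl and C5–C6 bonds are cut. A copper-catalysed conjugate addition (CuO2C(C4H3S) with a chiral phosphoramidite ligand) would transfer a methyl group from AlMe3 to C10 of the cyclohexenone A7. The resulting aluminium enolate at C5, made more reactive with MeLi, would then close ring B by intramolecular alkylation at the iodide-bearing C6 and give the decalinone A8.
- For: the copper-catalysed methyl addition to 3-substituted cyclohexenones is the best-precedented catalytic route to such a quaternary centre. On enantiocontrol at C10 this alternative is the strongest of the four, and ring A is six-membered from the start.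
- Against: A7 must be assembled in several steps. The ring closure is an alkylation of a weakly nucleophilic aluminium enolate by a β-branched primary iodide, where elimination competes.
- Against: A8 has only a C4 ketone. The C4 methyl carbinol, the C3 oxygen on the concave face and the C8 ketone (from the methylene group) must all still be made.
- Comparison: the chosen strategy has a shorter route to the ring system and gets the C3/C4 oxygen pattern from the key step itself, at the price of a resolution.

Key step: step 13

Remark on the chemistry: C8 is carried as its triisopropylsilyl enol ether from step 8 to step 15, so the key-step precursor 19 and product 20 differ from the free C8 ketones only in this spectator group. C7, α to the C8 ketone, is assumed to settle by equilibration as the equatorial 7β isomer found in the target.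

## Route

Step 1
Reactants: 1 angelic acid, (Z)-2-methylbut-2-enoic acid
Product: 2 angelyl alcohol, (Z)-2-methylbut-2-en-1-ol
Conditions: LiAlH4, Et2O, 0 °C; aq. potassium sodium tartrate work-up
Reagents that add atoms: none
Why: LiAlH4 reduction of the carboxylic acid to the primary allylic alcohol; the trisubstituted Z double bond is not reduced and should not isomerise under these non-acidic conditions.

Step 2
Reactants: 2 angelyl alcohol
Product: 3 [(2R,3S)-2,3-dimethyloxiran-2-yl]methanol
Conditions: Ti(OiPr)4 (cat.), D-(−)-diethyl tartrate (cat.), t-BuOOH, 4 Å molecular sieves, CH2Cl2, −20 °C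
Reagents that add atoms: tert-butyl hydroperoxide, CC(C)(C)OO
Why: Sharpless asymmetric epoxidation of an allylic alcohol; the D-(−)-tartrate ligand should direct oxygen to the face that gives the (2R,3S)-epoxy alcohol, and syn addition keeps CH2OH cis to the C3 methyl group.

Step 3
Reactants: 3 [(2R,3S)-2,3-dimethyloxiran-2-yl]methanol
Product: 4 (2S,3S)-2,3-dimethyloxirane-2-carboxylic acid (epoxyangelic acid)
Conditions: RuCl3 (cat.), NaIO4, MeCN–EtOAc–H2O, rt
Reagents that add atoms: water, O
Why: Catalytic RuO4 oxidation of the primary alcohol to the acid through the aldehyde hydrate; the epoxide and both stereocentres are untouched, and the C2 descriptor changes from R to S only because the substituent priorities change.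

Step 4
Reactants: 5 3-methylbutanal
Product: 6 3-methyl-2-methylidenebutanal (2-isopropylacrolein)
Conditions: aq. CH2O, pyrrolidine (cat.), propionic acid (cat.), i-PrOH, 45 °C
Reagents that add atoms: formaldehyde, C=O
Why: Mannich condensation and elimination (amine-catalysed α-methylenation of an aldehyde); the aldehyde has one α-position, so only one enal can form.

Step 5
Reactants: 6 3-methyl-2-methylidenebutanal
Product: 7 4-methyl-3-methylidenepentan-2-ol (racemic)
Conditions: MeMgBr, Et2O, −78 → 0 °C; then H2O
Reagents that add atoms: methylmagnesium bromide, C[Mg]Br
Why: 1,2-Addition of a Grignard reagent to an α-branched enal; the new stereocentre is of no consequence because it is oxidised in the next step.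

Step 6
Reactants: 7 4-methyl-3-methylidenepentan-2-ol
Product: 8 4-methyl-3-methylidenepentan-2-one (3-isopropylbut-3-en-2-one)
Conditions: Dess–Martin periodinane, NaHCO3, CH2Cl2, 0 °C → rt
Reagents that add atoms: none
Why: Dess–Martin oxidation of a secondary allylic alcohol under buffered, non-nucleophilic conditions that spare the polymerisable α-methylene ketone; the enone is used at once as a solution.

Step 7
Reactants: 8 4-methyl-3-methylidenepentan-2-one
Product: 9 triisopropyl[(4-methyl-3-methylidenepent-1-en-2-yl)oxy]silane (2-triisopropylsilyloxy-3-isopropylbuta-1,3-diene)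
Conditions: TIPSOTf, Et3N, CH2Cl2, 0 °C
Reagents that add atoms: triisopropylsilyl trifluoromethanesulfonate, CC(C)[Si](C(C)C)(C(C)C)OS(=O)(=O)C(F)(F)F
Why: Soft enolisation and O-silylation of a methyl ketone; the methyl group is the only enolisable α-position, so the cross-conjugated 2-silyloxydiene forms with one regiochemistry.

Step 8
Reactants: 9 2-triisopropylsilyloxy-3-isopropylbuta-1,3-diene; 10 3-methylcyclopent-2-en-1-one
Product: 11 racemic cis-hydrindenone, rac-(3aR,7aS)-3a-methyl-6-(propan-2-yl)-5-(triisopropylsilyloxy)-2,3,3a,4,7,7a-hexahydro-1H-inden-1-one (target locants: C3 ketone, 10-methyl, 7-isopropyl, 8-silyloxy, 7,8-ene, H-5 cis to CH3-10)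
Conditions: AlBr3/AlMe3 (about 5:1, substoichiometric), toluene–CH2Cl2, −15 → 0 °C
Reagents that add atoms: none
Why: Lewis-acid-catalysed Diels–Alder reaction of a hindered 2-silyloxydiene with a β-alkyl cycloalkenone under a mixed aluminium bromide/alkyl catalyst, a pairing used for such congested partners. The silyloxy group directs its adjacent terminus (C9) to the β-carbon of the enone (C10), giving the C8 oxygen and the quaternary C10 in the required 1,3-relationship. The cis ring fusion follows from suprafacial addition and is also the thermodynamic one, since C5 is enolisable.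

Step 9
Reactants: 11 racemic cis-hydrindenone; 12 (S)-N,S-dimethyl-S-phenylsulfoximine
Product: 14 (3R,5S,10R)-3α-hydroxy-3β-{[(S)-N-methyl-S-phenylsulfonimidoyl]methyl}-10-methyl-7-isopropyl-8-(triisopropylsilyloxy)-cis-hydrind-7-ene, via lithiated sulfoximine 13 (not isolated)
Conditions: 12, n-BuLi, THF, −78 °C; then 11; then H2O; chromatographic separation of the two diastereomers
Reagents that add atoms: none
Why: 1,2-Addition of an enantiopure α-lithio sulfoximine turns the two ketone enantiomers into diastereomeric β-hydroxysulfoximines (resolution of a ketone through covalent diastereomers). Each enantiomer should be attacked on its convex face, and the adduct of the (5S,10R)-ketone is identified, for instance by crystallography, and taken on.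

Step 10
Reactants: 14 β-hydroxysulfoximine
Product: 15 (3aR,7aS)-3a-methyl-6-(propan-2-yl)-5-(triisopropylsilyloxy)-2,3,3a,4,7,7a-hexahydro-1H-inden-1-one (target locants: 5S,10R)
Conditions: toluene, 110 °C
Reagents that add atoms: none
Why: Thermal retro-addition of a β-hydroxysulfoximine returns the ketone and the sulfoximine; no stereocentre of the bicycle is involved, so the ketone is released as a single enantiomer.

Step 11
Reactants: 15 (5S,10R)-hydrindenone; 16 ethyl vinyl ether
Product: 18 (3R,5S,10R)-3β-(1-ethoxyethenyl)-3α-hydroxy-10-methyl-7-isopropyl-8-(triisopropylsilyloxy)-cis-hydrind-7-ene, via 1-ethoxyvinyllithium 17 (not isolated)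
Conditions: 16, t-BuLi, THF, −78 → 0 °C; then 15, −78 °C; then H2O
Reagents that add atoms: none
Why: α-Lithiation of the vinyl ether gives an acyl anion equivalent that adds 1,2 to the cyclopentanone. Attack should come from the convex β face, which carries only H-5 and the C10 methyl group, whereas ring B folds under the α face; this sets C3 with the hydroxyl α. The silyl enol ether does not react with the organolithium.

Step 12
Reactants: 18 1-ethoxyethenyl carbinol
Product: 19 (3R,5S,10R)-3β-acetyl-3α-hydroxy-10-methyl-7-isopropyl-8-(triisopropylsilyloxy)-cis-hydrind-7-ene
Conditions: 0.1 M aq. HCl, THF, 0 °C, short time; NaHCO3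
Reagents that add atoms: water, O
Why: Acid hydrolysis of an enol ether by C-protonation; the 1,1-disubstituted ethoxyvinyl group protonates at its terminal CH2 far faster than the tetrasubstituted, hindered triisopropylsilyl enol ether at C7, so only the acetyl group is unmasked.

Step 13
Reactants: 19 3β-acetyl-3α-hydroxy cis-hydrindene
Product: 20 (4S,5S,10R)-4α-hydroxy-8-(triisopropylsilyloxy)-5βH-eudesm-7-en-3-one
Conditions: Al(OtBu)3, toluene, 80–100 °C; aq. potassium sodium tartrate work-up
Reagents that add atoms: none
Why: Al(OtBu)3 exchanges one alkoxide for the tertiary C3 hydroxyl and binds the acetyl oxygen, which holds the C3–O and C=O bonds syn in a five-membered chelate and makes the carbonyl carbon electrophilic. The C3–C5 bond, then roughly perpendicular to the carbonyl plane, shifts with its electron pair to the acetyl carbon with retention at C5 while the C3 alkoxide becomes the C3 ketone, which is an α-ketol (acyloin) rearrangement. The closest known reaction type is the Lewis-acid or aluminium-alkoxide D-homoannulation of 17-hydroxy-20-oxo steroids, in which an acetylcyclopentanol is enlarged in the same way. Ring A is closed by ring enlargement and not by a cyclisation: the five-membered ring C1–C2–C3–C5–C10 becomes six-membered by insertion of the former acetyl carbon, now C4, between C3 and C5. The new stereocentre C4 is controlled by the C3 configuration together with the syn chelate, because with the acetyl group on the β face and the two oxygens eclipsed C5 can reach only the carbonyl face that places the C4 oxygen α and the methyl group β. The step needs migration of C5 and not of C2; C5 is the more substituted carbon, and the rotamer that aligns C3–C5 keeps the acetyl methyl over the unhindered C2 methylene, whereas alignment of C3–C2 would press it against C5 and C6. The driving force is the relief of cyclopentane strain and the stronger chelate of the ring α-ketol. Al(OtBu)3 has no hydrogen on its carbinol carbons, so no Meerwein–Ponndorf–Verley reduction competes, and the silyl enol ether should be inert to this mild Lewis acid.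

Step 14
Reactants: 20 4α-hydroxy-3-ketone
Product: 21 (3R,4S,5S,10R)-8-(triisopropylsilyloxy)-5βH-eudesm-7-ene-3α,4α-diol
Conditions: NaBH4, MeOH–THF, −40 °C
Reagents that add atoms: none
Why: Borohydride reduction of the only ketone present. In the ring A chair with the C4 methyl equatorial and the C4 hydroxyl axial, hydride should enter axially from the β face, anti to the axial C–O bond (Felkin–Anh sense) and past only H-1β and H-5, giving the equatorial 3α-alcohol and thus the cis-diol.

Step 15
Reactants: 21 silyl enol ether diol
Product: 22 (3R,4S,5S,7R,10R)-3α,4α-dihydroxy-5βH-eudesman-8-one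
Conditions: TBAF, THF, 0 °C → rt; then K2CO3 (cat.), MeOH, rt
Reagents that add atoms: none
Why: Fluoride cleaves the Si–O bond and the C8 ketone forms on protonation; mild base then equilibrates C7 through the enolate. The 7β-isopropyl group is equatorial in the conformer that avoids the syn-diaxial C4/C10 methyl contact, while the 7α epimer would be syn-axial to C4, so the target configuration should prevail.

Step 16
Reactants: 22 diol ketone; 4 (2S,3S)-2,3-dimethyloxirane-2-carboxylic acid
Product: 24 (3R,4S,5S,7R,10R)-4α-hydroxy-8-oxo-5βH-eudesman-3α-yl (2S,3S)-2,3-dimethyloxirane-2-carboxylate, via mixed anhydride 23 (not isolated)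
Conditions: 4, 2,4,6-trichlorobenzoyl chloride, Et3N, THF, rt; then 22, DMAP, toluene, rt
Reagents that add atoms: none
Why: Yamaguchi esterification; the mixed anhydride of the hindered acid acylates the secondary equatorial 3α-hydroxyl and leaves the tertiary axial one alone. The acid has no α-hydrogen and the epoxide tolerates the basic medium; any minor enantiomer of 4 would end up as a separable diastereomer.

Step 17
Reactants: 24 hydroxy ester
Product: 25 target, (3R,4S,5S,7R,10R)-4α-acetoxy-8-oxo-5βH-eudesman-3α-yl (2S,3S)-2,3-dimethyloxirane-2-carboxylate
Conditions: Ac2O, DMAP, Et3N, CH2Cl2, 40 °C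
Reagents that add atoms: acetic anhydride, CC(=O)OC(C)=O
Why: DMAP-catalysed acetylation of a tertiary alcohol through the N-acetylpyridinium ion; the conditions are forcing but basic, so the epoxide and the C3 ester should survive, and no stereocentre is affected.

## Compound list

1 | angelic acid, (Z)-2-methylbut-2-enoic acid | C/C=C(/C)C(=O)O | starting material
2 | angelyl alcohol, (Z)-2-methylbut-2-en-1-ol | C/C=C(/C)CO | intermediate
3 | [(2R,3S)-2,3-dimethyloxiran-2-yl]methanol | OC[C@@]1(C)O[C@H]1C | intermediate
4 | (2S,3S)-2,3-dimethyloxirane-2-carboxylic acid | OC(=O)[C@@]1(C)O[C@H]1C | intermediate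
5 | 3-methylbutanal | CC(C)CC=O | starting material
6 | 3-methyl-2-methylidenebutanal | CC(C)C(=C)C=O | intermediate
7 | 4-methyl-3-methylidenepentan-2-ol (racemic) | CC(O)C(=C)C(C)C | intermediate
8 | 4-methyl-3-methylidenepentan-2-one | CC(=O)C(=C)C(C)C | intermediate
9 | triisopropyl[(4-methyl-3-methylidenepent-1-en-2-yl)oxy]silane | C=C(O[Si](C(C)C)(C(C)C)C(C)C)C(=C)C(C)C | intermediate
10 | 3-methylcyclopent-2-en-1-one | CC1=CC(=O)CC1 | starting material
11 | rac-(3aR,7aS)-3a-methyl-6-(propan-2-yl)-5-(triisopropylsilyloxy)-2,3,3a,4,7,7a-hexahydro-1H-inden-1-one (racemate, both enantiomers) | O=C1CC[C@]2(C)CC(O[Si](C(C)C)(C(C)C)C(C)C)=C(C(C)C)C[C@@H]21.O=C1CC[C@@]2(C)CC(O[Si](C(C)C)(C(C)C)C(C)C)=C(C(C)C)C[C@H]21 | intermediate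
12 | (S)-N,S-dimethyl-S-phenylsulfoximine | C[S@@](=O)(=NC)c1ccccc1 | starting material
13 | [(S)-N-methyl-S-phenylsulfonimidoyl]methyllithium | [Li]C[S@@](=O)(=NC)c1ccccc1 | intermediate (not isolated)
14 | (3R,5S,10R)-3α-hydroxy-3β-{[(S)-N-methyl-S-phenylsulfonimidoyl]methyl}-10-methyl-7-isopropyl-8-(triisopropylsilyloxy)-cis-hydrind-7-ene | CN=[S@@](=O)(c1ccccc1)C[C@@]1(O)CC[C@]2(C)CC(O[Si](C(C)C)(C(C)C)C(C)C)=C(C(C)C)C[C@@H]21 | intermediate
15 | (3aR,7aS)-3a-methyl-6-(propan-2-yl)-5-(triisopropylsilyloxy)-2,3,3a,4,7,7a-hexahydro-1H-inden-1-one | O=C1CC[C@]2(C)CC(O[Si](C(C)C)(C(C)C)C(C)C)=C(C(C)C)C[C@@H]21 | intermediate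
16 | ethyl vinyl ether | CCOC=C | starting material
17 | 1-ethoxyvinyllithium | [Li]C(=C)OCC | intermediate (not isolated)
18 | (3R,5S,10R)-3β-(1-ethoxyethenyl)-3α-hydroxy-10-methyl-7-isopropyl-8-(triisopropylsilyloxy)-cis-hydrind-7-ene | CCOC(=C)[C@@]1(O)CC[C@]2(C)CC(O[Si](C(C)C)(C(C)C)C(C)C)=C(C(C)C)C[C@@H]21 | intermediate
19 | (3R,5S,10R)-3β-acetyl-3α-hydroxy-10-methyl-7-isopropyl-8-(triisopropylsilyloxy)-cis-hydrind-7-ene (key-step precursor) | CC(=O)[C@@]1(O)CC[C@]2(C)CC(O[Si](C(C)C)(C(C)C)C(C)C)=C(C(C)C)C[C@@H]21 | intermediate
20 | (4S,5S,10R)-4α-hydroxy-8-(triisopropylsilyloxy)-5βH-eudesm-7-en-3-one (key-step product) | O[C@]1(C)C(=O)CC[C@]2(C)CC(O[Si](C(C)C)(C(C)C)C(C)C)=C(C(C)C)C[C@@H]21 | intermediate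
21 | (3R,4S,5S,10R)-8-(triisopropylsilyloxy)-5βH-eudesm-7-ene-3α,4α-diol | O[C@]1(C)[C@H](O)CC[C@]2(C)CC(O[Si](C(C)C)(C(C)C)C(C)C)=C(C(C)C)C[C@@H]21 | intermediate
22 | (3R,4S,5S,7R,10R)-3α,4α-dihydroxy-5βH-eudesman-8-one | O[C@]1(C)[C@H](O)CC[C@]2(C)CC(=O)[C@@H](C(C)C)C[C@@H]21 | intermediate
23 | (2S,3S)-2,3-dimethyloxirane-2-carboxylic 2,4,6-trichlorobenzoic anhydride | O=C(OC(=O)[C@@]1(C)O[C@H]1C)c1c(Cl)cc(Cl)cc1Cl | intermediate (not isolated)
24 | (3R,4S,5S,7R,10R)-4α-hydroxy-8-oxo-5βH-eudesman-3α-yl (2S,3S)-2,3-dimethyloxirane-2-carboxylate | O[C@]1(C)[C@H](OC(=O)[C@@]2(C)O[C@H]2C)CC[C@]2(C)CC(=O)[C@@H](C(C)C)C[C@@H]21 | intermediate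
25 | (3R,4S,5S,7R,10R)-4α-acetoxy-8-oxo-5βH-eudesman-3α-yl (2S,3S)-2,3-dimethyloxirane-2-carboxylate (CNP0221066.1) | CC(=O)O[C@]1(C)[C@H](OC(=O)[C@@]2(C)O[C@H]2C)CC[C@]2(C)CC(=O)[C@@H](C(C)C)C[C@@H]21 | target

## Step count and least certain steps

Total step count: 17. Longest linear sequence: 14 steps (steps 4 to 17, from 5 to 25); steps 1 to 3 make acid 4 for step 16.

**Step 13 (key step).** The most likely failures are a competing shift of C2 in place of C5, a second acyloin shift of the methyl group on prolonged heating that moves the carbonyl next to the ring fusion, and erosion of the chelate control over C4. The fallback sets out from 19 and uses the complementary pairing of C3 configuration and promoter. Dehydration with Burgess reagent, which can only eliminate toward C2 because H-5 is anti to the hydroxyl, gives the conjugated enone 3-acetyl-10-methyl-7-isopropyl-8-(triisopropylsilyloxy)-cis-hydrinda-2,7-diene F1. Conjugate reduction with KBH(s-Bu)3 and oxidation of the resulting enolate with 2-(phenylsulfonyl)-3-phenyloxaziridine from the convex face give the C3-epimeric acyloin F2 (3β-hydroxy, 3α-acetyl). Under KOH in MeOH the alkoxide and carbonyl oxygens turn anti, and the shift of C5 then leads to the same C4 configuration, so the sequence comes back to the route at 20.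

**Step 8.** The cycloaddition may stall at the β,β-disubstituted acceptor, the reaction may stop after the first C–C bond with loss of the silyl group and no ring closure, or the diene may oligomerise. The fallback sets out from 10 and raises the reactivity of the dienophile. α-Iodination (I2, pyridine) gives 2-iodo-3-methylcyclopent-2-en-1-one F3. Methoxycarbonylation (PdCl2(PPh3)2 cat., CO, MeOH, Et3N) gives methyl 2-methyl-5-oxocyclopent-1-ene-1-carboxylate F4, a doubly activated dienophile. Cycloaddition with 9 under ZnCl2 gives the racemic angular ester adduct F5. Demethoxycarbonylation with LiCl in wet DMSO at 130 °C (Krapcho) and protonation to the cis-fused ketone return to the route at 11.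

**Step 11.** The vinyllithium may attack partly from the concave face, or it may enolise the ketone. The fallback sets out from 15 and does not discard the concave-face adduct. The epimeric carbinol 3α-(1-ethoxyethenyl)-3β-hydroxy-10-methyl-7-isopropyl-8-(triisopropylsilyloxy)-cis-hydrind-7-ene F6 is separated and hydrolysed as in step 12 to the epimeric acyloin F2. F2 is rearranged with KOH in MeOH through the anti arrangement, as described for step 13, and returns to the route at 20. Each C3 epimer is thus matched with its own promoter.

**Step 12.** The silyl enol ether may hydrolyse along with the ethoxyvinyl group. The fallback sets out from 18 and accepts the loss of the silyl group. Aqueous HCl (1 M) in THF at rt unmasks both carbonyls and gives 3β-acetyl-3α-hydroxy-10-methyl-7-isopropyl-cis-hydrindan-8-one F7. Al(OtBu)3 in toluene then gives 4α-hydroxy-5βH-eudesmane-3,8-dione F8. NaBH4 at low temperature should reduce the C3 carbonyl, activated by the adjacent hydroxyl, ahead of the hindered C8 ketone. After equilibration of C7 with K2CO3 in MeOH the sequence returns to the route at 22.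

**Step 17.** Acylation of the axial tertiary hydroxyl may be slow, and 1,2-migration of the epoxy ester to O4 or elimination of the tertiary oxygen may compete. The fallback sets out from 22 and reverses the order of the two acylations. Trimethyl orthoacetate with catalytic camphorsulfonic acid gives the 3,4-cyclic methyl orthoacetate F9. Mild aqueous acid opens it to the axial ester, 4α-acetoxy-3α-hydroxy-5βH-eudesman-8-one F10. Yamaguchi esterification of the free equatorial 3α-hydroxyl with 4 then gives 25.

## Further compounds

F1 | step 13 | (5S,10R)-3-acetyl-10-methyl-7-isopropyl-8-(triisopropylsilyloxy)-cis-hydrinda-2,7-diene | CC(=O)C1=CC[C@]2(C)CC(O[Si](C(C)C)(C(C)C)C(C)C)=C(C(C)C)C[C@@H]21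
F2 | step 13 | (3S,5S,10R)-3α-acetyl-3β-hydroxy-10-methyl-7-isopropyl-8-(triisopropylsilyloxy)-cis-hydrind-7-ene | CC(=O)[C@]1(O)CC[C@]2(C)CC(O[Si](C(C)C)(C(C)C)C(C)C)=C(C(C)C)C[C@@H]21
F3 | step 8 | 2-iodo-3-methylcyclopent-2-en-1-one | CC1=C(I)C(=O)CC1
F4 | step 8 | methyl 2-methyl-5-oxocyclopent-1-ene-1-carboxylate | COC(=O)C1=C(C)CCC1=O
F5 | step 8 | racemic methyl cis-3a-methyl-1-oxo-6-(propan-2-yl)-5-(triisopropylsilyloxy)-2,3,3a,4,7,7a-hexahydro-1H-indene-7a-carboxylate (both enantiomers) | O=C1CC[C@]2(C)CC(O[Si](C(C)C)(C(C)C)C(C)C)=C(C(C)C)C[C@@]21C(=O)OC.O=C1CC[C@@]2(C)CC(O[Si](C(C)C)(C(C)C)C(C)C)=C(C(C)C)C[C@]21C(=O)OC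
F6 | step 11 | (3S,5S,10R)-3α-(1-ethoxyethenyl)-3β-hydroxy-10-methyl-7-isopropyl-8-(triisopropylsilyloxy)-cis-hydrind-7-ene | CCOC(=C)[C@]1(O)CC[C@]2(C)CC(O[Si](C(C)C)(C(C)C)C(C)C)=C(C(C)C)C[C@@H]21
F7 | step 12 | 3β-acetyl-3α-hydroxy-10-methyl-7β-isopropyl-cis-hydrindan-8-one | CC(=O)[C@@]1(O)CC[C@]2(C)CC(=O)[C@@H](C(C)C)C[C@@H]21
F8 | step 12 | 4α-hydroxy-5βH-eudesmane-3,8-dione | O[C@]1(C)C(=O)CC[C@]2(C)CC(=O)[C@@H](C(C)C)C[C@@H]21
F9 | step 17 | 3α,4α-O-(1-methoxyethylidene)-5βH-eudesman-8-one (mixture of epimers at the orthoester carbon) | COC3(C)O[C@]1(C)[C@H](O3)CC[C@]2(C)CC(=O)[C@@H](C(C)C)C[C@@H]21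
F10 | step 17 | 4α-acetoxy-3α-hydroxy-5βH-eudesman-8-one | CC(=O)O[C@]1(C)[C@H](O)CC[C@]2(C)CC(=O)[C@@H](C(C)C)C[C@@H]21
A1 | alternative 1 | 3-methylcyclohex-2-en-1-one | CC1=CC(=O)CCC1
A2 | alternative 1 | allene (propadiene) | C=C=C
A3 | alternative 1 | cis-6-methyl-8-methylenebicyclo[4.2.0]octan-2-one | O=C1CCC[C@]2(C)CC(=C)[C@@H]21
A4 | alternative 2 | 2-methoxy-5-methyl-1,4-benzoquinone | COC1=CC(=O)C(C)=CC1=O
A5 | alternative 2 | 2-(tert-butyldimethylsilyloxy)-3-isopropylbuta-1,3-diene | C=C(O[Si](C)(C)C(C)(C)C)C(=C)C(C)C
A6 | alternative 2 | cis-fused cycloadduct of A4 and A5, a 2-methoxy-ene-1,4-dione with the C8 tert-butyldimethylsilyl enol ether (target locants) | O=C1C(OC)=CC(=O)[C@]2(C)CC(O[Si](C)(C)C(C)(C)C)=C(C(C)C)C[C@@H]21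
A7 | alternative 3 | 3-[2-(1-iodo-3-methylbutan-2-yl)prop-2-en-1-yl]cyclohex-2-en-1-one (C7 configured as in A8) | O=C1C=C(CC(=C)[C@@H](C(C)C)CI)CCC1
A8 | alternative 3 | cis-10-methyl-7-isopropyl-8-methylidenedecalin-4-one (target locants) | O=C1CCC[C@]2(C)CC(=C)[C@@H](C(C)C)C[C@@H]21
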